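## Retrosynthetic overview

- The target comes from a macrocyclic epoxy alcohol by ester reduction, acylation at C4 and desilylation; the 5,6-epoxide comes from a hydroxyl-directed epoxidation of the (E)-cycloundecenol.
- The 11-membered carbocycle is the only carbocycle and is formed first, by intramolecular Horner–Wadsworth–Emmons olefination at C9=C10; the oxirane is formed second.
- The C1–C11 bond and the quaternary centre C1 come from a Claisen rearrangement of an allyl vinyl ether, with chirality transferred from the C3 carbinol.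
- The C3 carbinol (C2–C3 bond) comes from a Nozaki–Hiyama–Kishi coupling of an (E)-vinyl iodide with an α-PMB-oxy aldehyde.
- C3' is bought as (S)-5-oxotetrahydrofuran-2-carboxylic acid; C4 is set by (R)-glyceraldehyde acetonide, whose own centre is later excised.

Assumption: 5-chloropent-2-yne is taken as a commercial compound.
Locants C1–C11 and C1'–C4' in the Why lines follow the target: C1 quaternary ring carbon, C2=C3, C4 ester-bearing carbon, C5/C6 epoxide, C9 the CH2OH-bearing carbon, C3' the side-chain carbinol.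

## Route

Step 1
Reactants: 1 (S)-5-oxotetrahydrofuran-2-carboxylic acid
Product: 3 (S)-5-acetyldihydrofuran-2(3H)-one, via acid chloride 2 (not isolated)
Conditions: (COCl)2, DMF (cat.), CH2Cl2, 0 °C to rt; then MeMgBr, Fe(acac)3 (3 mol%), THF, −78 °C
Reagents that add atoms: methylmagnesium bromide, C[Mg]Br
Why: Acid chloride formation followed by iron-catalysed acylation of the Grignard reagent stops at the methyl ketone without touching the lactone, and the bought stereocentre (later C3') is not involved.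

Step 2
Reactants: 3 (S)-5-acetyldihydrofuran-2(3H)-one
Product: 4 (S)-5-(prop-1-en-2-yl)dihydrofuran-2(3H)-one
Conditions: Zn, CH2Br2, TiCl4, THF, −40 to 5 °C; then 3, CH2Cl2, rt
Reagents that add atoms: dibromomethane, BrCBr
Why: Takai–Lombardo methylenation is non-basic and selective for the ketone over the lactone, so the epimerisable oxygen-bearing centre keeps its (S) configuration.

Step 3
Reactants: 4 (S)-5-(prop-1-en-2-yl)dihydrofuran-2(3H)-one
Product: 6 (S)-2-methylhept-1-en-6-yn-3-ol, via lactol 5 (not isolated)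
Conditions: i-Bu2AlH (1.05 equiv), CH2Cl2, −78 °C; then MeOH, K2CO3, dimethyl (1-diazo-2-oxopropyl)phosphonate, 0 °C to rt
Reagents that add atoms: dimethyl (1-diazo-2-oxopropyl)phosphonate, CC(=O)C(=[N+]=[N-])P(=O)(OC)OC
Why: Partial reduction to the lactol and Seyferth–Gilbert homologation with the Ohira–Bestmann reagent on the open hydroxy aldehyde give the terminal alkyne while the carbinol centre is untouched.

Step 4
Reactants: 6 (S)-2-methylhept-1-en-6-yn-3-ol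
Product: 7 (S)-tert-butyldimethyl[(2-methylhept-1-en-6-yn-3-yl)oxy]silane
Conditions: TBSCl, imidazole, DMF, rt
Reagents that add atoms: tert-butyldimethylsilyl chloride, CC(C)(C)[Si](C)(C)Cl
Why: Standard silylation protects the secondary allylic alcohol for the organometallic steps that follow.

Step 5
Reactants: 7 (S)-tert-butyldimethyl[(2-methylhept-1-en-6-yn-3-yl)oxy]silane
Product: 9 tert-butyl{[(3S,6E)-7-iodo-2,6-dimethylhepta-1,6-dien-3-yl]oxy}dimethylsilane, via alkenylalane 8 (not isolated)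
Conditions: Me3Al, Cp2ZrCl2 (20 mol%), CH2Cl2, 0 °C to rt; then I2, THF, −30 °C
Reagents that add atoms: trimethylaluminium, C[Al](C)C; iodine, [I][I]
Why: Negishi zirconium-catalysed carboalumination adds methyl and aluminium syn across the terminal alkyne (methyl to the internal carbon), and iodinolysis with retention gives only the (E)-iodide.

Step 6
Reactants: 10 5-chloropent-2-yne
Product: 12 (E)-5-chloro-2-iodopent-2-ene, via alkenylzirconocene 11 (not isolated)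
Conditions: Cp2Zr(H)Cl (1.5 equiv), THF, rt to 40 °C; then I2, 0 °C
Reagents that add atoms: iodine, [I][I]
Why: Hydrozirconation adds H and Zr syn, with zirconium settling on the less hindered methyl-bearing carbon after equilibration, and iodinolysis with retention gives the (E)-2-iodoalkene.

Step 7
Reactants: 12 (E)-5-chloro-2-iodopent-2-ene; 13 (R)-2,2-dimethyl-1,3-dioxolane-4-carbaldehyde
Product: 16 (1S,2E)-5-chloro-1-[(4R)-2,2-dimethyl-1,3-dioxolan-4-yl]-2-methylpent-2-en-1-ol, via alkenyllithium 14 (not isolated), via alkenyltitanium 15 (not isolated)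
Conditions: t-BuLi (2 equiv), Et2O, −78 °C; ClTi(Oi-Pr)3, −78 to −40 °C; then 13, −78 to −20 °C
Reagents that add atoms: none
Why: Iodine–lithium exchange with retention, transmetalation and addition of the non-chelating alkenyltitanium follow the Felkin–Anh model (anti), so the bought dioxolane centre sets the new carbinol (later C4) as (S).

Step 8
Reactants: 16 (1S,2E)-5-chloro-1-[(4R)-2,2-dimethyl-1,3-dioxolan-4-yl]-2-methylpent-2-en-1-ol
Product: 17 (4R)-4-{(1S,2E)-5-chloro-1-[(4-methoxyphenyl)methoxy]-2-methylpent-2-en-1-yl}-2,2-dimethyl-1,3-dioxolane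
Conditions: NaH, 4-methoxybenzyl bromide, THF/DMF, 0 °C to rt
Reagents that add atoms: 4-methoxybenzyl bromide, COc1ccc(CBr)cc1
Why: Williamson etherification protects C4–OH as a PMB ether that can later be removed without touching silyl ethers.

Step 9
Reactants: 17 (4R)-4-{(1S,2E)-5-chloro-1-[(4-methoxyphenyl)methoxy]-2-methylpent-2-en-1-yl}-2,2-dimethyl-1,3-dioxolane
Product: 18 methyl (5E,7S)-2-(dimethoxyphosphoryl)-7-[(4R)-2,2-dimethyl-1,3-dioxolan-4-yl]-7-[(4-methoxyphenyl)methoxy]-6-methylhept-5-enoate (1:1 at C2)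
Conditions: trimethyl phosphonoacetate (2 equiv), NaH, NaI, DMF, 60 °C
Reagents that add atoms: trimethyl phosphonoacetate, COC(=O)CP(=O)(OC)OC
Why: Finkelstein-assisted C-alkylation of the phosphonoacetate anion by the primary chloride installs C9; the new centre is an inconsequential mixture that is erased in step 13.

Step 10
Reactants: 18 methyl (5E,7S)-2-(dimethoxyphosphoryl)-7-[(4R)-2,2-dimethyl-1,3-dioxolan-4-yl]-7-[(4-methoxyphenyl)methoxy]-6-methylhept-5-enoate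
Product: 19 methyl (5E,7S)-2-(dimethoxyphosphoryl)-7-[(4-methoxyphenyl)methoxy]-6-methyl-8-oxooct-5-enoate
Conditions: H5IO6 (1.5 equiv), EtOAc, rt
Reagents that add atoms: none
Why: Periodic acid hydrolyses the terminal acetonide and cleaves the glycol (Malaprade) in one operation, which removes the controlling dioxolane centre and unveils C3 as the aldehyde without touching C4.

Step 11
Reactants: 9 tert-butyl{[(3S,6E)-7-iodo-2,6-dimethylhepta-1,6-dien-3-yl]oxy}dimethylsilane; 19 methyl (5E,7S)-2-(dimethoxyphosphoryl)-7-[(4-methoxyphenyl)methoxy]-6-methyl-8-oxooct-5-enoate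
Product: 21 methyl (5E,7S,8R,9E,13S)-13-{[tert-butyl(dimethyl)silyl]oxy}-2-(dimethoxyphosphoryl)-8-hydroxy-7-[(4-methoxyphenyl)methoxy]-6,10,14-trimethylpentadeca-5,9,14-trienoate, via alkenylchromium 20 (not isolated)
Conditions: CrCl2 (6 equiv), NiCl2 (2 mol%), DMSO, rt
Reagents that add atoms: none
Why: Nozaki–Hiyama–Kishi coupling tolerates the acidic phosphonoacetate and the epimerisable aldehyde, and the alkenylchromium adds in the Felkin–Anh sense (PMB-ether oxygen anti to the nucleophile) to give the 7,8-anti (8R) alcohol with the alkene geometry of 9 retained.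

Step 12
Reactants: 21 methyl (5E,7S,8R,9E,13S)-13-{[tert-butyl(dimethyl)silyl]oxy}-2-(dimethoxyphosphoryl)-8-hydroxy-7-[(4-methoxyphenyl)methoxy]-6,10,14-trimethylpentadeca-5,9,14-trienoate
Product: 23 methyl (5E,7R,8E,10S)-10-[(3S)-3-{[tert-butyl(dimethyl)silyl]oxy}-4-methylpent-4-en-1-yl]-2-(dimethoxyphosphoryl)-7-[(4-methoxyphenyl)methoxy]-6,10-dimethyl-12-oxododeca-5,8-dienoate, via allyl vinyl ether 22 (not isolated)
Conditions: Pd(OAc)2 (5 mol%), 1,10-phenanthroline (5 mol%), triethylene glycol divinyl ether, 80 °C; then 150 °C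
Reagents that add atoms: triethylene glycol divinyl ether, C=COCCOCCOCCOC=C
Why: Palladium-catalysed vinyl transfer followed by Claisen rearrangement through a chair with the C4 substituent equatorial forms the C1–C11 bond on one face of the (E)-trisubstituted alkene, so the (R)-carbinol at C3 is transferred into the (S) quaternary centre C1 and the new C2=C3 bond is E.

Step 13
Reactants: 23 methyl (5E,7R,8E,10S)-10-[(3S)-3-{[tert-butyl(dimethyl)silyl]oxy}-4-methylpent-4-en-1-yl]-2-(dimethoxyphosphoryl)-7-[(4-methoxyphenyl)methoxy]-6,10-dimethyl-12-oxododeca-5,8-dienoate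
Product: 24 methyl (1E,4S,5E,7R,8E)-4-[(3S)-3-{[tert-butyl(dimethyl)silyl]oxy}-4-methylpent-4-en-1-yl]-7-[(4-methoxyphenyl)methoxy]-4,8-dimethylcycloundeca-1,5,8-triene-1-carboxylate
Conditions: LiCl, DBU, MeCN, 0.001 M (slow addition), rt to 50 °C
Reagents that add atoms: none
Why: Intramolecular Horner–Wadsworth–Emmons olefination (Masamune–Roush conditions, high dilution) closes the 11-membered ring, and both the kinetic preference of the α-substituted phosphonoacetate and ring strain favour the enoate with C8 and C11 cis.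

Step 14
Reactants: 24 methyl (1E,4S,5E,7R,8E)-4-[(3S)-3-{[tert-butyl(dimethyl)silyl]oxy}-4-methylpent-4-en-1-yl]-7-[(4-methoxyphenyl)methoxy]-4,8-dimethylcycloundeca-1,5,8-triene-1-carboxylate
Product: 25 methyl (1E,4S,5E,7R,8E)-4-[(3S)-3-{[tert-butyl(dimethyl)silyl]oxy}-4-methylpent-4-en-1-yl]-7-hydroxy-4,8-dimethylcycloundeca-1,5,8-triene-1-carboxylate
Conditions: DDQ (1.2 equiv), CH2Cl2/pH 7 buffer, 0 °C
Reagents that add atoms: none
Why: Oxidative PMB cleavage frees the C4 hydroxyl while both silyl-protected and ester functions stay intact; the reaction is stopped at full conversion to avoid oxidation of the bis-allylic alcohol.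

Step 15
Reactants: 25 methyl (1E,4S,5E,7R,8E)-4-[(3S)-3-{[tert-butyl(dimethyl)silyl]oxy}-4-methylpent-4-en-1-yl]-7-hydroxy-4,8-dimethylcycloundeca-1,5,8-triene-1-carboxylate
Product: 26 methyl (1S,2R,3E,5S,7E,11S)-5-[(3S)-3-{[tert-butyl(dimethyl)silyl]oxy}-4-methylpent-4-en-1-yl]-2-hydroxy-1,5-dimethyl-12-oxabicyclo[9.1.0]dodeca-3,7-diene-8-carboxylate
Conditions: mCPBA (1.05 equiv), NaHCO3, CH2Cl2, −20 to 0 °C
Reagents that add atoms: 3-chloroperbenzoic acid, OOC(=O)c1cccc(Cl)c1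
Why: In this hydroxyl-directed (Henbest) epoxidation the trans-cycloalkene holds ring carbon C3 out of the C5=C6 plane on the inner face, so C4–H eclipses the alkene and the hydroxyl, at about 120 degrees on the exposed face, delivers the peracid there to give the threo 5,6-epoxide, while the enoate and the hindered or less substituted alkenes react more slowly.

Step 16
Reactants: 26 methyl (1S,2R,3E,5S,7E,11S)-5-[(3S)-3-{[tert-butyl(dimethyl)silyl]oxy}-4-methylpent-4-en-1-yl]-2-hydroxy-1,5-dimethyl-12-oxabicyclo[9.1.0]dodeca-3,7-diene-8-carboxylate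
Product: 27 (1S,2R,3E,5S,7E,11S)-5-[(3S)-3-{[tert-butyl(dimethyl)silyl]oxy}-4-methylpent-4-en-1-yl]-8-(hydroxymethyl)-1,5-dimethyl-12-oxabicyclo[9.1.0]dodeca-3,7-dien-2-ol
Conditions: i-Bu2AlH (4 equiv), CH2Cl2, −78 °C
Reagents that add atoms: none
Why: 1,2-Reduction of the conjugated methyl ester gives the allylic alcohol at −78 °C, where the epoxide is not opened.

Step 17
Reactants: 27 (1S,2R,3E,5S,7E,11S)-5-[(3S)-3-{[tert-butyl(dimethyl)silyl]oxy}-4-methylpent-4-en-1-yl]-8-(hydroxymethyl)-1,5-dimethyl-12-oxabicyclo[9.1.0]dodeca-3,7-dien-2-ol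
Product: 28 (1S,2R,3E,5S,7E,11S)-5-[(3S)-3-{[tert-butyl(dimethyl)silyl]oxy}-4-methylpent-4-en-1-yl]-8-({[tert-butyl(dimethyl)silyl]oxy}methyl)-1,5-dimethyl-12-oxabicyclo[9.1.0]dodeca-3,7-dien-2-ol
Conditions: TBSCl (1.1 equiv), imidazole, CH2Cl2, 0 °C
Reagents that add atoms: tert-butyldimethylsilyl chloride, CC(C)(C)[Si](C)(C)Cl
Why: Silylation is selective for the primary allylic alcohol over the hindered secondary alcohol flanked by the epoxide.

Step 18
Reactants: 28 (1S,2R,3E,5S,7E,11S)-5-[(3S)-3-{[tert-butyl(dimethyl)silyl]oxy}-4-methylpent-4-en-1-yl]-8-({[tert-butyl(dimethyl)silyl]oxy}methyl)-1,5-dimethyl-12-oxabicyclo[9.1.0]dodeca-3,7-dien-2-ol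
Product: 29 (1R,2R,3E,5S,7E,11S)-5-[(3S)-3-{[tert-butyl(dimethyl)silyl]oxy}-4-methylpent-4-en-1-yl]-8-({[tert-butyl(dimethyl)silyl]oxy}methyl)-1,5-dimethyl-12-oxabicyclo[9.1.0]dodeca-3,7-dien-2-yl 3-methylbut-2-enoate
Conditions: 3-methylbut-2-enoyl chloride (3 equiv), pyridine, DMAP (cat.), CH2Cl2, 0 °C to rt
Reagents that add atoms: 3-methylbut-2-enoyl chloride, CC(C)=CC(=O)Cl
Why: DMAP-catalysed acylation esterifies C4–OH with retention, and pyridine rather than a stronger amine avoids deconjugation of the senecioyl group (the descriptor at the epoxide carbon changes only because of CIP priorities).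

Step 19
Reactants: 29 (1R,2R,3E,5S,7E,11S)-5-[(3S)-3-{[tert-butyl(dimethyl)silyl]oxy}-4-methylpent-4-en-1-yl]-8-({[tert-butyl(dimethyl)silyl]oxy}methyl)-1,5-dimethyl-12-oxabicyclo[9.1.0]dodeca-3,7-dien-2-yl 3-methylbut-2-enoate
Product: 30 (1R,2R,3E,5S,7E,11S)-5-[(3S)-3-hydroxy-4-methylpent-4-en-1-yl]-8-(hydroxymethyl)-1,5-dimethyl-12-oxabicyclo[9.1.0]dodeca-3,7-dien-2-yl 3-methylbut-2-enoate
Conditions: TBAF, AcOH (1:1), THF, 0 °C to rt
Reagents that add atoms: none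
Why: Buffered fluoride desilylation removes both silyl ethers without acyl migration or epoxide opening and gives the target.

## Compound list

1 | (S)-5-oxotetrahydrofuran-2-carboxylic acid | OC(=O)[C@@H]1CCC(=O)O1 | starting material
2 | (S)-5-oxotetrahydrofuran-2-carbonyl chloride | ClC(=O)[C@@H]1CCC(=O)O1 | intermediate
3 | (S)-5-acetyldihydrofuran-2(3H)-one | CC(=O)[C@@H]1CCC(=O)O1 | intermediate
4 | (S)-5-(prop-1-en-2-yl)dihydrofuran-2(3H)-one | C=C(C)[C@@H]1CCC(=O)O1 | intermediate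
5 | (5S)-5-(prop-1-en-2-yl)tetrahydrofuran-2-ol (lactol, both anomers) | C=C(C)[C@@H]1CCC(O)O1 | intermediate
6 | (S)-2-methylhept-1-en-6-yn-3-ol | C=C(C)[C@@H](O)CCC#C | intermediate
7 | (S)-tert-butyldimethyl[(2-methylhept-1-en-6-yn-3-yl)oxy]silane | C=C(C)[C@@H](O[Si](C)(C)C(C)(C)C)CCC#C | intermediate
8 | [(1E,5S)-5-{[tert-butyl(dimethyl)silyl]oxy}-2,6-dimethylhepta-1,6-dien-1-yl]dimethylalane | C=C(C)[C@@H](O[Si](C)(C)C(C)(C)C)CC/C(C)=C/[Al](C)C | intermediate
9 | tert-butyl{[(3S,6E)-7-iodo-2,6-dimethylhepta-1,6-dien-3-yl]oxy}dimethylsilane | C=C(C)[C@@H](O[Si](C)(C)C(C)(C)C)CC/C(C)=C/I | intermediate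
10 | 5-chloropent-2-yne | CC#CCCCl | starting material
11 | chloro[(2E)-5-chloropent-2-en-2-yl]bis(cyclopentadienyl)zirconium | Cl[Zr](C1C=CC=C1)(C1C=CC=C1)/C(C)=C/CCCl | intermediate
12 | (E)-5-chloro-2-iodopent-2-ene | I/C(C)=C/CCCl | intermediate
13 | (R)-2,2-dimethyl-1,3-dioxolane-4-carbaldehyde | O=C[C@H]1COC(C)(C)O1 | starting material
14 | [(2Z)-5-chloropent-2-en-2-yl]lithium (lithium trans to the chain) | [Li]/C(C)=C/CCCl | intermediate
15 | [(2E)-5-chloropent-2-en-2-yl]tris(propan-2-olato)titanium | CC(C)O[Ti](OC(C)C)(OC(C)C)/C(C)=C/CCCl | intermediate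
16 | (1S,2E)-5-chloro-1-[(4R)-2,2-dimethyl-1,3-dioxolan-4-yl]-2-methylpent-2-en-1-ol | ClCC/C=C(\C)[C@H](O)[C@H]1COC(C)(C)O1 | intermediate
17 | (4R)-4-{(1S,2E)-5-chloro-1-[(4-methoxyphenyl)methoxy]-2-methylpent-2-en-1-yl}-2,2-dimethyl-1,3-dioxolane | ClCC/C=C(\C)[C@H](OCc1ccc(OC)cc1)[C@H]1COC(C)(C)O1 | intermediate
18 | methyl (5E,7S)-2-(dimethoxyphosphoryl)-7-[(4R)-2,2-dimethyl-1,3-dioxolan-4-yl]-7-[(4-methoxyphenyl)methoxy]-6-methylhept-5-enoate (1:1 at C2) | COC(=O)C(CC/C=C(\C)[C@H](OCc1ccc(OC)cc1)[C@H]1COC(C)(C)O1)P(=O)(OC)OC | intermediate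
19 | methyl (5E,7S)-2-(dimethoxyphosphoryl)-7-[(4-methoxyphenyl)methoxy]-6-methyl-8-oxooct-5-enoate (1:1 at C2) | COC(=O)C(CC/C=C(\C)[C@H](OCc1ccc(OC)cc1)C=O)P(=O)(OC)OC | intermediate
20 | dichloro[(1E,5S)-5-{[tert-butyl(dimethyl)silyl]oxy}-2,6-dimethylhepta-1,6-dien-1-yl]chromium | C=C(C)[C@@H](O[Si](C)(C)C(C)(C)C)CC/C(C)=C/[Cr](Cl)Cl | intermediate
21 | methyl (5E,7S,8R,9E,13S)-13-{[tert-butyl(dimethyl)silyl]oxy}-2-(dimethoxyphosphoryl)-8-hydroxy-7-[(4-methoxyphenyl)methoxy]-6,10,14-trimethylpentadeca-5,9,14-trienoate | C=C(C)[C@@H](O[Si](C)(C)C(C)(C)C)CC/C(C)=C/[C@@H](O)[C@@H](OCc1ccc(OC)cc1)/C(C)=C/CCC(C(=O)OC)P(=O)(OC)OC | intermediate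
22 | methyl (5E,7S,8R,9E,13S)-13-{[tert-butyl(dimethyl)silyl]oxy}-2-(dimethoxyphosphoryl)-8-(ethenyloxy)-7-[(4-methoxyphenyl)methoxy]-6,10,14-trimethylpentadeca-5,9,14-trienoate | C=C(C)[C@@H](O[Si](C)(C)C(C)(C)C)CC/C(C)=C/[C@@H](OC=C)[C@@H](OCc1ccc(OC)cc1)/C(C)=C/CCC(C(=O)OC)P(=O)(OC)OC | intermediate
23 | methyl (5E,7R,8E,10S)-10-[(3S)-3-{[tert-butyl(dimethyl)silyl]oxy}-4-methylpent-4-en-1-yl]-2-(dimethoxyphosphoryl)-7-[(4-methoxyphenyl)methoxy]-6,10-dimethyl-12-oxododeca-5,8-dienoate | C=C(C)[C@@H](O[Si](C)(C)C(C)(C)C)CC[C@@](C)(CC=O)/C=C/[C@@H](OCc1ccc(OC)cc1)/C(C)=C/CCC(C(=O)OC)P(=O)(OC)OC | intermediate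
24 | methyl (1E,4S,5E,7R,8E)-4-[(3S)-3-{[tert-butyl(dimethyl)silyl]oxy}-4-methylpent-4-en-1-yl]-7-[(4-methoxyphenyl)methoxy]-4,8-dimethylcycloundeca-1,5,8-triene-1-carboxylate | C=C(C)[C@@H](O[Si](C)(C)C(C)(C)C)CC[C@]1(C)/C=C/[C@@H](OCc2ccc(OC)cc2)/C(C)=C/CC/C(C(=O)OC)=C\C1 | intermediate
25 | methyl (1E,4S,5E,7R,8E)-4-[(3S)-3-{[tert-butyl(dimethyl)silyl]oxy}-4-methylpent-4-en-1-yl]-7-hydroxy-4,8-dimethylcycloundeca-1,5,8-triene-1-carboxylate | C=C(C)[C@@H](O[Si](C)(C)C(C)(C)C)CC[C@]1(C)/C=C/[C@@H](O)/C(C)=C/CC/C(C(=O)OC)=C\C1 | intermediate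
26 | methyl (1S,2R,3E,5S,7E,11S)-5-[(3S)-3-{[tert-butyl(dimethyl)silyl]oxy}-4-methylpent-4-en-1-yl]-2-hydroxy-1,5-dimethyl-12-oxabicyclo[9.1.0]dodeca-3,7-diene-8-carboxylate | C=C(C)[C@@H](O[Si](C)(C)C(C)(C)C)CC[C@]1(C)/C=C/[C@@H](O)[C@]2(C)O[C@H]2CC/C(C(=O)OC)=C\C1 | intermediate
27 | (1S,2R,3E,5S,7E,11S)-5-[(3S)-3-{[tert-butyl(dimethyl)silyl]oxy}-4-methylpent-4-en-1-yl]-8-(hydroxymethyl)-1,5-dimethyl-12-oxabicyclo[9.1.0]dodeca-3,7-dien-2-ol | C=C(C)[C@@H](O[Si](C)(C)C(C)(C)C)CC[C@]1(C)/C=C/[C@@H](O)[C@]2(C)O[C@H]2CC/C(CO)=C\C1 | intermediate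
28 | (1S,2R,3E,5S,7E,11S)-5-[(3S)-3-{[tert-butyl(dimethyl)silyl]oxy}-4-methylpent-4-en-1-yl]-8-({[tert-butyl(dimethyl)silyl]oxy}methyl)-1,5-dimethyl-12-oxabicyclo[9.1.0]dodeca-3,7-dien-2-ol | C=C(C)[C@@H](O[Si](C)(C)C(C)(C)C)CC[C@]1(C)/C=C/[C@@H](O)[C@]2(C)O[C@H]2CC/C(CO[Si](C)(C)C(C)(C)C)=C\C1 | intermediate
29 | (1R,2R,3E,5S,7E,11S)-5-[(3S)-3-{[tert-butyl(dimethyl)silyl]oxy}-4-methylpent-4-en-1-yl]-8-({[tert-butyl(dimethyl)silyl]oxy}methyl)-1,5-dimethyl-12-oxabicyclo[9.1.0]dodeca-3,7-dien-2-yl 3-methylbut-2-enoate | C=C(C)[C@@H](O[Si](C)(C)C(C)(C)C)CC[C@]1(C)/C=C/[C@@H](OC(=O)C=C(C)C)[C@]2(C)O[C@H]2CC/C(CO[Si](C)(C)C(C)(C)C)=C\C1 | intermediate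
30 | (1R,2R,3E,5S,7E,11S)-5-[(3S)-3-hydroxy-4-methylpent-4-en-1-yl]-8-(hydroxymethyl)-1,5-dimethyl-12-oxabicyclo[9.1.0]dodeca-3,7-dien-2-yl 3-methylbut-2-enoate | C=C(C)[C@@H](O)CC[C@]1(C)/C=C/[C@@H](OC(=O)C=C(C)C)[C@]2(C)O[C@H]2CC/C(CO)=C\C1 | target

## Step count and risks

Total step count: 19.
Longest linear sequence: 14 steps (steps 1–5 then 11–19; the branch of steps 6–10 then 11–19 is equally long).

The three steps most likely to fail:

1. Step 11 (coupling, anti selectivity at the new carbinol). A poor anti:syn ratio would carry through the Claisen step as the wrong configuration at C1. The fallback sets out from 21 as obtained (mixture of carbinol epimers). Dess–Martin periodinane (CH2Cl2, NaHCO3, rt) oxidises it to the enone methyl (5E,7S,9E,13S)-13-{[tert-butyl(dimethyl)silyl]oxy}-2-(dimethoxyphosphoryl)-7-[(4-methoxyphenyl)methoxy]-6,10,14-trimethyl-8-oxopentadeca-5,9,14-trienoate F1. Zn(BH4)2 (Et2O, −30 °C) then reduces the ketone through the zinc chelate with the PMB-ether oxygen, hydride entering opposite C6, to give the anti alcohol. The route is rejoined at 21.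

2. Step 12 (vinyl transfer to a hindered secondary allylic alcohol, then Claisen). If vinyl transfer stalls, the fallback sets out from 21. Heating with N,N-dimethylacetamide dimethyl acetal (xylene, 140 °C, Eschenmoser–Claisen, same chair and same chirality transfer) gives the amide methyl (5E,7R,8E,10S)-10-[(3S)-3-{[tert-butyl(dimethyl)silyl]oxy}-4-methylpent-4-en-1-yl]-12-(dimethylamino)-2-(dimethoxyphosphoryl)-7-[(4-methoxyphenyl)methoxy]-6,10-dimethyl-12-oxododeca-5,8-dienoate F2. Cp2Zr(H)Cl (THF, rt) reduces the tertiary amide to the aldehyde in the presence of the methyl ester. The route is rejoined at 23.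

3. Step 15 (sense and site of the peracid epoxidation in the macrocycle). The facial outcome rests on a conformational argument and is the least certain step; if the erythro epoxide dominates, the fallback sets out from 25 and switches to vanadium-directed epoxidation on the C7 epimer, with inversion on esterification.
   - MnO2 (CH2Cl2) gives the dienone methyl (1E,4S,5E,8E)-4-[(3S)-3-{[tert-butyl(dimethyl)silyl]oxy}-4-methylpent-4-en-1-yl]-4,8-dimethyl-7-oxocycloundeca-1,5,8-triene-1-carboxylate F3.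
   - NaBH4, CeCl3·7H2O (MeOH, −40 °C) gives 25 (recycled) and its separable epimer methyl (1E,4S,5E,7S,8E)-4-[(3S)-3-{[tert-butyl(dimethyl)silyl]oxy}-4-methylpent-4-en-1-yl]-7-hydroxy-4,8-dimethylcycloundeca-1,5,8-triene-1-carboxylate F4.
   - VO(acac)2, t-BuOOH (CH2Cl2, 0 °C) gives the erythro epoxy alcohol, which carries the epoxide configuration of the target: methyl (1S,2S,3E,5S,7E,11S)-5-[(3S)-3-{[tert-butyl(dimethyl)silyl]oxy}-4-methylpent-4-en-1-yl]-2-hydroxy-1,5-dimethyl-12-oxabicyclo[9.1.0]dodeca-3,7-diene-8-carboxylate F5.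
   - i-Bu2AlH (CH2Cl2, −78 °C) gives the diol (1S,2S,3E,5S,7E,11S)-5-[(3S)-3-{[tert-butyl(dimethyl)silyl]oxy}-4-methylpent-4-en-1-yl]-8-(hydroxymethyl)-1,5-dimethyl-12-oxabicyclo[9.1.0]dodeca-3,7-dien-2-ol F6.
   - TBSCl, imidazole gives the silyl ether (1S,2S,3E,5S,7E,11S)-5-[(3S)-3-{[tert-butyl(dimethyl)silyl]oxy}-4-methylpent-4-en-1-yl]-8-({[tert-butyl(dimethyl)silyl]oxy}methyl)-1,5-dimethyl-12-oxabicyclo[9.1.0]dodeca-3,7-dien-2-ol F7.
   - Mitsunobu esterification (PPh3, diisopropyl azodicarboxylate, 3-methylbut-2-enoic acid, toluene) inverts the carbinol. The route is rejoined at 29.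

Further compounds
F1 | step 11 | methyl (5E,7S,9E,13S)-13-{[tert-butyl(dimethyl)silyl]oxy}-2-(dimethoxyphosphoryl)-7-[(4-methoxyphenyl)methoxy]-6,10,14-trimethyl-8-oxopentadeca-5,9,14-trienoate | C=C(C)[C@@H](O[Si](C)(C)C(C)(C)C)CC/C(C)=C/C(=O)[C@@H](OCc1ccc(OC)cc1)/C(C)=C/CCC(C(=O)OC)P(=O)(OC)OC
F2 | step 12 | methyl (5E,7R,8E,10S)-10-[(3S)-3-{[tert-butyl(dimethyl)silyl]oxy}-4-methylpent-4-en-1-yl]-12-(dimethylamino)-2-(dimethoxyphosphoryl)-7-[(4-methoxyphenyl)methoxy]-6,10-dimethyl-12-oxododeca-5,8-dienoate | C=C(C)[C@@H](O[Si](C)(C)C(C)(C)C)CC[C@@](C)(CC(=O)N(C)C)/C=C/[C@@H](OCc1ccc(OC)cc1)/C(C)=C/CCC(C(=O)OC)P(=O)(OC)OC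
F3 | step 15 | methyl (1E,4S,5E,8E)-4-[(3S)-3-{[tert-butyl(dimethyl)silyl]oxy}-4-methylpent-4-en-1-yl]-4,8-dimethyl-7-oxocycloundeca-1,5,8-triene-1-carboxylate | C=C(C)[C@@H](O[Si](C)(C)C(C)(C)C)CC[C@]1(C)/C=C/C(=O)/C(C)=C/CC/C(C(=O)OC)=C\C1
F4 | step 15 | methyl (1E,4S,5E,7S,8E)-4-[(3S)-3-{[tert-butyl(dimethyl)silyl]oxy}-4-methylpent-4-en-1-yl]-7-hydroxy-4,8-dimethylcycloundeca-1,5,8-triene-1-carboxylate | C=C(C)[C@@H](O[Si](C)(C)C(C)(C)C)CC[C@]1(C)/C=C/[C@H](O)/C(C)=C/CC/C(C(=O)OC)=C\C1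
F5 | step 15 | methyl (1S,2S,3E,5S,7E,11S)-5-[(3S)-3-{[tert-butyl(dimethyl)silyl]oxy}-4-methylpent-4-en-1-yl]-2-hydroxy-1,5-dimethyl-12-oxabicyclo[9.1.0]dodeca-3,7-diene-8-carboxylate | C=C(C)[C@@H](O[Si](C)(C)C(C)(C)C)CC[C@]1(C)/C=C/[C@H](O)[C@]2(C)O[C@H]2CC/C(C(=O)OC)=C\C1
F6 | step 15 | (1S,2S,3E,5S,7E,11S)-5-[(3S)-3-{[tert-butyl(dimethyl)silyl]oxy}-4-methylpent-4-en-1-yl]-8-(hydroxymethyl)-1,5-dimethyl-12-oxabicyclo[9.1.0]dodeca-3,7-dien-2-ol | C=C(C)[C@@H](O[Si](C)(C)C(C)(C)C)CC[C@]1(C)/C=C/[C@H](O)[C@]2(C)O[C@H]2CC/C(CO)=C\C1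
F7 | step 15 | (1S,2S,3E,5S,7E,11S)-5-[(3S)-3-{[tert-butyl(dimethyl)silyl]oxy}-4-methylpent-4-en-1-yl]-8-({[tert-butyl(dimethyl)silyl]oxy}methyl)-1,5-dimethyl-12-oxabicyclo[9.1.0]dodeca-3,7-dien-2-ol | C=C(C)[C@@H](O[Si](C)(C)C(C)(C)C)CC[C@]1(C)/C=C/[C@H](O)[C@]2(C)O[C@H]2CC/C(CO[Si](C)(C)C(C)(C)C)=C\C1
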